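The only stereocentre, C4, carries ring B; exchanging ring B for a second CH2CO2tBu arm turns C4 into the prochiral carbon of a 3-arylglutarate whose ring A hydroxyl at C8a lies ortho to it. A chiral phosphoric acid then lets this phenol lactonise onto one of the two enantiotopic ester arms, forming the O1–C2 bond, the lactone ring and the C4 configuration in one operation. The precursor is the achiral di-tert-butyl 3-arylglutarate bearing the C8 acyl group, benzyl ethers at O5 and O7 and a free C8a–OH; it is made by alkoxide opening of the racemic lactone, which also recycles the wrong enantiomer. The surviving arm is later annulated to ring B.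

Key step: step 7

Assumption: the sense of induction of the phosphoric acid cannot be predicted; (R)-TRIP, (R)-3,3'-bis(2,4,6-triisopropylphenyl)-1,1'-binaphthyl-2,2'-diyl hydrogen phosphate, is written, and its enantiomer is taken if it proves to favour the other arm.

Design remark: tert-butyl esters are kept because they resist uncatalysed closure and leave an acid-labile handle orthogonal to the aryl lactone. Benzyl ethers are kept because they can be removed last under neutral conditions.

Step 1
Reactants: 1 phloroglucinol; 2 3-phenylpropanoic acid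
Product: 3 3-phenyl-1-(2,4,6-trihydroxyphenyl)propan-1-one
Conditions: BF3·OEt2 (neat, as solvent), 90 °C; aq. NaOAc work-up
Reagents that add atoms: none
Why: Friedel–Crafts acylation with the free acid under BF3 activation should work because 1 is one of the most nucleophilic arenes, its symmetry leaves no regiochemical choice, and the first acyl group deactivates the ring against a second acylation.

Step 2
Reactants: 3 3-phenyl-1-(2,4,6-trihydroxyphenyl)propan-1-one
Product: 4 1-[2,4-bis(benzyloxy)-6-hydroxyphenyl]-3-phenylpropan-1-one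
Conditions: BnBr (2.1 equiv), K2CO3, acetone, reflux
Reagents that add atoms: benzyl bromide, BrCc1ccccc1
Why: Williamson ether synthesis: the para hydroxyl and one ortho hydroxyl are alkylated, after which the last ortho hydroxyl is locked in a hydrogen bond to the ketone and should stay free, and this is the oxygen that becomes O1.

Step 3
Reactants: 4 1-[2,4-bis(benzyloxy)-6-hydroxyphenyl]-3-phenylpropan-1-one
Product: 6 4,6-bis(benzyloxy)-2-hydroxy-3-(3-phenylpropanoyl)benzaldehyde, via salicyl alcohol 5 (not isolated)
Conditions: MgCl2, Et3N, (CH2O)n, MeCN, reflux; then 1 M HCl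
Reagents that add atoms: formaldehyde (used as paraformaldehyde), C=O
Why: Casnati–Skattebøl ortho-formylation: the magnesium phenoxide delivers formaldehyde only to the single free carbon ortho to its oxygen and the resulting salicyl alcohol is oxidised by hydride transfer to a second formaldehyde, so the free hydroxyl fixes the regiochemistry, and the non-acidic conditions spare the benzyl ethers and avoid the chromone formation that Vilsmeier conditions would risk.

Step 4
Reactants: 6 4,6-bis(benzyloxy)-2-hydroxy-3-(3-phenylpropanoyl)benzaldehyde; 7 2,2-dimethyl-1,3-dioxane-4,6-dione (Meldrum's acid)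
Product: 9 5,7-bis(benzyloxy)-2-oxo-8-(3-phenylpropanoyl)-2H-chromene-3-carboxylic acid, via arylidene Meldrum's acid 8 (not isolated)
Conditions: piperidinium acetate (10 mol%), EtOH, 70 °C
Reagents that add atoms: none
Why: Knoevenagel condensation gives the arylidene Meldrum's acid, whose carbonyl is attacked by the neighbouring phenol with loss of acetone (the standard entry to coumarin-3-carboxylic acids), which installs C2, C3 and C4 and activates C4 for the next step.

Step 5
Reactants: 9 5,7-bis(benzyloxy)-2-oxo-8-(3-phenylpropanoyl)-2H-chromene-3-carboxylic acid; 10 3-(tert-butoxy)-3-oxopropanoic acid (mono-tert-butyl malonate)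
Product: 12 tert-butyl 2-[(4RS)-5,7-bis(benzyloxy)-2-oxo-8-(3-phenylpropanoyl)chroman-4-yl]acetate (racemate), via Michael adduct diacid 11 (not isolated)
Conditions: N-methylmorpholine (1.5 equiv), THF, rt → 50 °C
Reagents that add atoms: none
Why: Doubly decarboxylative Michael addition: the amine-generated enolate of the malonic half-ester adds to C4 of the alkylidene-malonate-like coumarin-3-carboxylic acid and both β-carbonyl acids of the adduct lose CO2 on warming, leaving the CH2CO2tBu arm at C4, while a tertiary amine cannot aminolyse the aryl lactone.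

Step 6
Reactants: 12 tert-butyl 2-[(4RS)-5,7-bis(benzyloxy)-2-oxo-8-(3-phenylpropanoyl)chroman-4-yl]acetate
Product: 13 di-tert-butyl 3-[4,6-bis(benzyloxy)-2-hydroxy-3-(3-phenylpropanoyl)phenyl]pentanedioate (achiral)
Conditions: KOtBu (1.2 equiv), tBuOH/THF, 0 °C; AcOH quench
Reagents that add atoms: potassium tert-butoxide, CC(C)(C)[O-].[K+]
Why: Transesterification by alkoxide: tert-butoxide adds to the activated aryl lactone carbonyl and expels the ortho-acyl-stabilised phenoxide, so both arms become identical and C4 loses its chirality, and the same treatment returns any unwanted lactone enantiomer to this diester.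

Step 7
Reactants: 13 di-tert-butyl 3-[4,6-bis(benzyloxy)-2-hydroxy-3-(3-phenylpropanoyl)phenyl]pentanedioate
Product: 14 tert-butyl 2-[(4R)-5,7-bis(benzyloxy)-2-oxo-8-(3-phenylpropanoyl)chroman-4-yl]acetate (R by priority only; same spatial arrangement as the 4S target)
Conditions: (R)-TRIP (10 mol%), PhMe, 40 °C
Reagents that add atoms: none
Why: Proposed new method: the phosphoric acid activates one ester carbonyl through its acidic proton while its phosphoryl oxygen accepts the hydrogen bond of the C8a–OH, so the phenol adds to that carbonyl and the tetrahedral intermediate collapses with loss of tert-butanol, which should not re-open the aryl lactone under acid and so makes the choice of arm kinetic. The closest known reaction type is the chiral phosphoric acid-catalysed desymmetrising lactonisation of prochiral hydroxy di-tert-butyl esters, shown for aliphatic alcohols; a phenol is a weaker nucleophile, but the two ortho substituents (C8a–OH and C5–OBn) hold an ester arm over the hydroxyl much as in a trimethyl lock. The lactone ring closes in the 6-exo-trig mode, oxygen attacking C2 with the carbonyl oxygen outside the new ring. The new stereocentre C4 is set by catalyst control, the chiral pocket of the doubly hydrogen-bonded acid deciding which of the two enantiotopic CH2CO2tBu arms is attacked. The step needs selection between enantiotopic groups and a slow background reaction: the bulky tert-butyl esters and the internal hydrogen bond of the phenol to the C8 ketone should suppress uncatalysed closure, and since only the C8a oxygen is free, only the O1–C2 bond can form.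

Step 8
Reactants: 14 tert-butyl 2-[(4R)-5,7-bis(benzyloxy)-2-oxo-8-(3-phenylpropanoyl)chroman-4-yl]acetate
Product: 15 2-[(4R)-5,7-bis(benzyloxy)-2-oxo-8-(3-phenylpropanoyl)chroman-4-yl]acetic acid
Conditions: TFA/CH2Cl2 (1:4), 0 °C → rt
Reagents that add atoms: none
Why: Acidolysis of the tert-butyl ester by alkyl–oxygen cleavage through the tert-butyl cation should be selective because the aryl lactone, the benzyl aryl ethers and the ketone have no comparably labile bond in anhydrous acid, and C4 is not involved.

Step 9
Reactants: 15 2-[(4R)-5,7-bis(benzyloxy)-2-oxo-8-(3-phenylpropanoyl)chroman-4-yl]acetic acid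
Product: 17 2-[(4R)-5,7-bis(benzyloxy)-2-oxo-8-(3-phenylpropanoyl)chroman-4-yl]acetaldehyde, via acid chloride 16 (not isolated)
Conditions: (COCl)2, DMF (cat.), CH2Cl2, 0 °C → rt; evaporate; then Bu3SnH, Pd(PPh3)4 (3 mol%), PhMe, rt
Reagents that add atoms: none
Why: Acid chloride formation followed by palladium-catalysed tin hydride reduction (oxidative addition of zerovalent palladium into the C–Cl bond, hydride transfer, reductive elimination) should stop at the aldehyde and leave the ketone, the lactone and the benzyl ethers alone, which borane or aluminium hydride reagents would not.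

Step 10
Reactants: 17 2-[(4R)-5,7-bis(benzyloxy)-2-oxo-8-(3-phenylpropanoyl)chroman-4-yl]acetaldehyde; 18 but-3-en-2-one
Product: 20 (4S)-5,7-bis(benzyloxy)-4-(4-oxocyclohex-2-en-1-yl)-8-(3-phenylpropanoyl)chroman-2-one (both epimers at the cyclohexenyl carbon), via keto aldehyde 19 (not isolated)
Conditions: (S)-diphenylprolinol methyl ether (10 mol%), ethyl 3,4-dihydroxybenzoate (20 mol%), CHCl3, 4 °C → rt; then PhMe, TsOH·H2O (20 mol%), 80 °C
Reagents that add atoms: none
Why: Robinson annulation in two stages: enamine-catalysed Michael addition of the aldehyde to the vinyl ketone (the hindered prolinol ether forms the enamine but should be too encumbered and too dilute to aminolyse the aryl lactone), then acid-catalysed intramolecular aldol condensation of the methyl ketone onto the aldehyde, the only closure that gives an unstrained ring; the new stereocentre is left uncontrolled because step 11 removes it, and C4, being β to the carbonyl, cannot epimerise.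

Step 11
Reactants: 20 (4S)-5,7-bis(benzyloxy)-4-(4-oxocyclohex-2-en-1-yl)-8-(3-phenylpropanoyl)chroman-2-one
Product: 22 (4S)-5,7-bis(benzyloxy)-4-(4-hydroxyphenyl)-8-(3-phenylpropanoyl)chroman-2-one, via dienone 21 (not isolated)
Conditions: Pd(OCOCF3)2 (5 mol%), 2-(dimethylamino)pyridine (10 mol%), TsOH (20 mol%), O2 (1 atm), DMSO, 80 °C
Reagents that add atoms: none
Why: Aerobic dehydrogenation catalysed by divalent palladium: the palladium enolate of the enone undergoes β-hydride elimination to the cross-conjugated dienone, which tautomerises at once to the phenol while oxygen regenerates the catalyst; C4 of the chroman bears no activated hydrogen and should keep its configuration, and any dehydrogenation of the 3-phenylpropanoyl chain would be repaired by the hydrogenation of step 12.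

Step 12
Reactants: 22 (4S)-5,7-bis(benzyloxy)-4-(4-hydroxyphenyl)-8-(3-phenylpropanoyl)chroman-2-one
Product: 23 (4S)-5,7-dihydroxy-4-(4-hydroxyphenyl)-8-(3-phenylpropanoyl)chroman-2-one
Conditions: H2 (1 atm), 10% Pd/C, EtOAc, rt
Reagents that add atoms: none
Why: Catalytic hydrogenolysis of the two benzyl aryl ethers under neutral conditions in a non-nucleophilic solvent should free the C5 and C7 hydroxyls without touching the aryl lactone, the chelated aryl ketone or the C4–H bond, so the configuration set in step 7 is carried into the target.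

Compound list
1 | phloroglucinol | Oc1cc(O)cc(O)c1 | starting material
2 | 3-phenylpropanoic acid | OC(=O)CCc1ccccc1 | starting material
3 | 3-phenyl-1-(2,4,6-trihydroxyphenyl)propan-1-one | O=C(CCc1ccccc1)c1c(O)cc(O)cc1O | intermediate
4 | 1-[2,4-bis(benzyloxy)-6-hydroxyphenyl]-3-phenylpropan-1-one | O=C(CCc1ccccc1)c1c(OCc2ccccc2)cc(OCc2ccccc2)cc1O | intermediate
5 | 1-[4,6-bis(benzyloxy)-2-hydroxy-3-(hydroxymethyl)phenyl]-3-phenylpropan-1-one | OCc1c(OCc2ccccc2)cc(OCc2ccccc2)c(C(=O)CCc2ccccc2)c1O | intermediate (not isolated)
6 | 4,6-bis(benzyloxy)-2-hydroxy-3-(3-phenylpropanoyl)benzaldehyde | O=Cc1c(OCc2ccccc2)cc(OCc2ccccc2)c(C(=O)CCc2ccccc2)c1O | intermediate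
7 | 2,2-dimethyl-1,3-dioxane-4,6-dione (Meldrum's acid) | CC1(C)OC(=O)CC(=O)O1 | starting material
8 | 5-{[4,6-bis(benzyloxy)-2-hydroxy-3-(3-phenylpropanoyl)phenyl]methylidene}-2,2-dimethyl-1,3-dioxane-4,6-dione | CC1(C)OC(=O)C(=Cc2c(OCc3ccccc3)cc(OCc3ccccc3)c(C(=O)CCc3ccccc3)c2O)C(=O)O1 | intermediate (not isolated)
9 | 5,7-bis(benzyloxy)-2-oxo-8-(3-phenylpropanoyl)-2H-chromene-3-carboxylic acid | OC(=O)C1=Cc2c(OCc3ccccc3)cc(OCc3ccccc3)c(C(=O)CCc3ccccc3)c2OC1=O | intermediate
10 | 3-(tert-butoxy)-3-oxopropanoic acid (mono-tert-butyl malonate) | CC(C)(C)OC(=O)CC(O)=O | starting material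
11 | 5,7-bis(benzyloxy)-4-[2-(tert-butoxy)-1-carboxy-2-oxoethyl]-2-oxo-8-(3-phenylpropanoyl)chromane-3-carboxylic acid (racemic, diastereomer mixture) | OC(=O)C1C(C(C(O)=O)C(=O)OC(C)(C)C)c2c(OCc3ccccc3)cc(OCc3ccccc3)c(C(=O)CCc3ccccc3)c2OC1=O | intermediate (not isolated)
12 | tert-butyl 2-[(4RS)-5,7-bis(benzyloxy)-2-oxo-8-(3-phenylpropanoyl)chroman-4-yl]acetate (racemate) | O=C1CC(CC(=O)OC(C)(C)C)c2c(OCc3ccccc3)cc(OCc3ccccc3)c(C(=O)CCc3ccccc3)c2O1 | intermediate
13 | di-tert-butyl 3-[4,6-bis(benzyloxy)-2-hydroxy-3-(3-phenylpropanoyl)phenyl]pentanedioate (achiral) | CC(C)(C)OC(=O)CC(CC(=O)OC(C)(C)C)c1c(OCc2ccccc2)cc(OCc2ccccc2)c(C(=O)CCc2ccccc2)c1O | intermediate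
14 | tert-butyl 2-[(4R)-5,7-bis(benzyloxy)-2-oxo-8-(3-phenylpropanoyl)chroman-4-yl]acetate | O=C1C[C@@H](CC(=O)OC(C)(C)C)c2c(OCc3ccccc3)cc(OCc3ccccc3)c(C(=O)CCc3ccccc3)c2O1 | intermediate
15 | 2-[(4R)-5,7-bis(benzyloxy)-2-oxo-8-(3-phenylpropanoyl)chroman-4-yl]acetic acid | O=C1C[C@@H](CC(O)=O)c2c(OCc3ccccc3)cc(OCc3ccccc3)c(C(=O)CCc3ccccc3)c2O1 | intermediate
16 | 2-[(4S)-5,7-bis(benzyloxy)-2-oxo-8-(3-phenylpropanoyl)chroman-4-yl]acetyl chloride (S by priority only) | O=C1C[C@@H](CC(Cl)=O)c2c(OCc3ccccc3)cc(OCc3ccccc3)c(C(=O)CCc3ccccc3)c2O1 | intermediate (not isolated)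
17 | 2-[(4R)-5,7-bis(benzyloxy)-2-oxo-8-(3-phenylpropanoyl)chroman-4-yl]acetaldehyde | O=C1C[C@@H](CC=O)c2c(OCc3ccccc3)cc(OCc3ccccc3)c(C(=O)CCc3ccccc3)c2O1 | intermediate
18 | but-3-en-2-one | CC(=O)C=C | starting material
19 | 2-[(4S)-5,7-bis(benzyloxy)-2-oxo-8-(3-phenylpropanoyl)chroman-4-yl]-5-oxohexanal (both epimers at C2 of the hexanal) | O=C1C[C@@H](C(C=O)CCC(C)=O)c2c(OCc3ccccc3)cc(OCc3ccccc3)c(C(=O)CCc3ccccc3)c2O1 | intermediate (not isolated)
20 | (4S)-5,7-bis(benzyloxy)-4-(4-oxocyclohex-2-en-1-yl)-8-(3-phenylpropanoyl)chroman-2-one (both epimers at the cyclohexenyl carbon) | O=C1C[C@@H](C2C=CC(=O)CC2)c2c(OCc3ccccc3)cc(OCc3ccccc3)c(C(=O)CCc3ccccc3)c2O1 | intermediate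
21 | (4S)-5,7-bis(benzyloxy)-4-(4-oxocyclohexa-2,5-dien-1-yl)-8-(3-phenylpropanoyl)chroman-2-one | O=C1C[C@@H](C2C=CC(=O)C=C2)c2c(OCc3ccccc3)cc(OCc3ccccc3)c(C(=O)CCc3ccccc3)c2O1 | intermediate (not isolated)
22 | (4S)-5,7-bis(benzyloxy)-4-(4-hydroxyphenyl)-8-(3-phenylpropanoyl)chroman-2-one | O=C1C[C@@H](c2ccc(O)cc2)c2c(OCc3ccccc3)cc(OCc3ccccc3)c(C(=O)CCc3ccccc3)c2O1 | intermediate
23 | (4S)-5,7-dihydroxy-4-(4-hydroxyphenyl)-8-(3-phenylpropanoyl)chroman-2-one | O=C1C[C@@H](c2ccc(O)cc2)c2c(O)cc(O)c(C(=O)CCc3ccccc3)c2O1 | target

Total step count: 12. Longest linear sequence: 12 steps, from 1 to 23.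

Steps most likely to fail

Step 7. The acid may fail to discriminate between the two enantiotopic ester arms, or may not turn over at all because the hydrogen-bonded phenol is too weak a nucleophile. The fallback is a resolution. Racemic lactone 12, which step 5 delivers directly, would be separated by preparative supercritical-fluid chromatography on an amylose tris(3,5-dimethylphenylcarbamate) stationary phase. The (4R) fraction is 14, where the route is rejoined. The other fraction, tert-butyl 2-[(4S)-5,7-bis(benzyloxy)-2-oxo-8-(3-phenylpropanoyl)chroman-4-yl]acetate F1, would be opened to 13 under the conditions of step 6 and kept for further closure trials.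

Step 10. The secondary amine may open the aryl lactone, or the aldehyde may condense with itself faster than it adds to the enone. The fallback removes the amine. Aldehyde 17 would be converted with TMSCl, Et3N and NaI in MeCN into its silyl enol ether (4S)-5,7-bis(benzyloxy)-8-(3-phenylpropanoyl)-4-[2-(trimethylsilyloxy)ethenyl]chroman-2-one F2. This would add to 18 in a Lewis acid-promoted Mukaiyama–Michael reaction (BF3·OEt2, CH2Cl2, −78 °C) to give keto aldehyde 19 after aqueous work-up. Acid-catalysed cyclisation as in step 10 then returns to 20.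

Step 5. The hindered, electron-rich C4 may not accept the weakly nucleophilic half-ester enolate, or the half-ester may lose CO2 before it adds. The fallback separates C–C bond formation from decarboxylation. Aldehyde 6 would be heated with ethyl (triphenylphosphoranylidene)acetate in N,N-diethylaniline to give, by Wittig olefination and lactonisation, the coumarin 5,7-bis(benzyloxy)-8-(3-phenylpropanoyl)-2H-chromen-2-one F3. The silyl ketene acetal tert-butyl[(1-tert-butoxyethenyl)oxy]dimethylsilane F4, made from tert-butyl acetate with LiN(iPr)2 and TBSCl, would then be added to C4 in a Mukaiyama–Michael reaction under catalytic TBSOTf. Aqueous work-up should give racemic 12, where the route is rejoined.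

Further compounds
F1 | step 7 | tert-butyl 2-[(4S)-5,7-bis(benzyloxy)-2-oxo-8-(3-phenylpropanoyl)chroman-4-yl]acetate | O=C1C[C@H](CC(=O)OC(C)(C)C)c2c(OCc3ccccc3)cc(OCc3ccccc3)c(C(=O)CCc3ccccc3)c2O1
F2 | step 10 | (4S)-5,7-bis(benzyloxy)-8-(3-phenylpropanoyl)-4-[2-(trimethylsilyloxy)ethenyl]chroman-2-one (E/Z mixture) | O=C1C[C@@H](C=CO[Si](C)(C)C)c2c(OCc3ccccc3)cc(OCc3ccccc3)c(C(=O)CCc3ccccc3)c2O1
F3 | step 5 | 5,7-bis(benzyloxy)-8-(3-phenylpropanoyl)-2H-chromen-2-one | O=C1C=Cc2c(OCc3ccccc3)cc(OCc3ccccc3)c(C(=O)CCc3ccccc3)c2O1
F4 | step 5 | tert-butyl[(1-tert-butoxyethenyl)oxy]dimethylsilane | C=C(OC(C)(C)C)O[Si](C)(C)C(C)(C)C
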